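**Plan**

- Cuts: the acid is first tied back to O5 as a six-membered lactone (side chain numbered as octanoic acid, core as chroman-4-one). Then C8–prenyl, O1–C2 and C4a–C4 are cut. The last cuts are chain C3–C4, chain C2–C3 and O5–chain C1.
- Enabling feature: the benzylic stereocentre (chain C3) sits on C6, ortho to the free 5-hydroxyl. O5, C5, C6 and chain C3 are therefore the four atoms of an o-quinone methide heterodiene; a vinyl ether supplies chain C2 and C1 and closes a temporary benzopyran (ring C) on the arene (ring A).
- Forward: 2,4,6-trihydroxybenzaldehyde is protected twice, brominated beside the remaining OH and O-methylated, so bromine marks the later C8 and C4a is the only free arene carbon. Ring C is built in the key step and oxidised to the lactone, ring B (the chromanone) is closed on C4a, bromine is exchanged for prenyl, and ring C is opened last.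
- Stereochemistry: chain C3 (R) comes from the (1S,2R)-trans-2-phenylcyclohexyl vinyl ether in the endo cycloaddition. C2 (S) and C3 (R), cis, come from a quinidine-catalysed oxa-Michael closure with kinetic protonation.

Key step: step 7

Remark (assumption): the usual facial model for this vinyl ether (s-trans enol ether, carbinol C–H in the enol ether plane, phenyl covering one face, endo approach) is taken to hold for the 2,6-dioxygenated methide. On that model the (1S,2R) auxiliary gives the (2R,4R) adduct (with a 4-alkyl group, R denotes the spatial arrangement that is S in the 4-aryl series); the enantiomeric auxiliary would be substituted without other change if the sense proved opposite.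

Remark (assumption): the sense of induction of cinchona alkaloids in the oxa-Michael closure of o-tigloylphenols flanked by a lactone oxygen (quinine leading to the 2R,3S-cis chromanone) is taken to carry over, hence quinidine for the 2S,3R series.

**Route**

Step 1
Reactants: 1 2,4,6-trihydroxybenzaldehyde
Product: 2 2-hydroxy-4,6-bis(methoxymethoxy)benzaldehyde
Conditions: MOMCl (2.1 equiv), i-Pr2NEt, CH2Cl2, 0 °C → rt
Reagents that add atoms: chloromethyl methyl ether, COCCl
Why: MOM ether formation (O-alkylation) should stop at the bis-ether because the third hydroxyl stays hydrogen-bonded to the aldehyde, the usual outcome for this aldehyde with two equivalents of the chloride.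

Step 2
Reactants: 2 2-hydroxy-4,6-bis(methoxymethoxy)benzaldehyde
Product: 3 3-bromo-2-hydroxy-4,6-bis(methoxymethoxy)benzaldehyde
Conditions: NBS (1.0 equiv), CH2Cl2, −20 → 0 °C
Reagents that add atoms: N-bromosuccinimide, O=C1CCC(=O)N1Br
Why: electrophilic aromatic bromination is directed by the free chelated phenol to its ortho carbon C3 (flanked by OH and one OMOM) rather than to C5 between two OMOM groups, and one equivalent at low temperature limits dibromination, so this step marks the later C8.

Step 3
Reactants: 3 3-bromo-2-hydroxy-4,6-bis(methoxymethoxy)benzaldehyde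
Product: 4 3-bromo-2-methoxy-4,6-bis(methoxymethoxy)benzaldehyde
Conditions: MeI, K2CO3, DMF, rt
Reagents that add atoms: iodomethane, CI
Why: Williamson ether synthesis in DMF methylates even a hydrogen-bonded, flanked phenol, while the MOM ethers, the aldehyde and the aryl bromide are inert.

Step 4
Reactants: 4 3-bromo-2-methoxy-4,6-bis(methoxymethoxy)benzaldehyde
Product: 5 3-bromo-4,6-dihydroxy-2-methoxybenzaldehyde
Conditions: 3 M HCl, THF, 50 °C
Reagents that add atoms: none
Why: acid-catalysed acetal hydrolysis removes both MOM groups, and the aryl methyl ether, the bromide and the aldehyde are stable to dilute HCl.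

Step 5
Reactants: 5 3-bromo-4,6-dihydroxy-2-methoxybenzaldehyde
Product: 6 3-bromo-4,6-bis(tert-butoxycarbonyloxy)-2-methoxybenzaldehyde
Conditions: Boc2O (2.3 equiv), DMAP (cat.), i-Pr2NEt, THF, 0 °C → rt
Reagents that add atoms: di-tert-butyl dicarbonate, CC(C)(C)OC(=O)OC(=O)OC(C)(C)C
Why: DMAP-catalysed carbonate formation converts both phenols, the chelated ortho one included, into tert-butyl carbonates and so provides the ortho Boc-oxy aldehyde that the cascade needs.

Step 6
Reactants: 7 (1S,2R)-trans-2-phenylcyclohexanol
Product: 8 (1S,2R)-trans-2-phenylcyclohexyl vinyl ether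
Conditions: ethyl vinyl ether (solvent), Hg(OAc)2 (cat.), reflux
Reagents that add atoms: ethyl vinyl ether, C=COCC
Why: mercury-diacetate-catalysed transetherification with excess ethyl vinyl ether is the standard vinyl transfer to a hindered secondary alcohol and does not touch its stereocentres.

Step 7
Reactants: 6 3-bromo-4,6-bis(tert-butoxycarbonyloxy)-2-methoxybenzaldehyde; 9 pentylmagnesium bromide; 8 (1S,2R)-trans-2-phenylcyclohexyl vinyl ether
Product: 13 tert-butyl (2R,4R)-6-bromo-5-methoxy-4-pentyl-2-{[(1S,2R)-2-phenylcyclohexyl]oxy}chroman-7-yl carbonate, via bromomagnesium alkoxide 10 (not isolated), via benzylic carbonate phenoxide 11 (not isolated), via E o-quinone methide 12 (not isolated)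
Conditions: 8 (3 equiv), Et2O, −78 °C; 9 (1.05 equiv); −78 °C → rt; aq. NH4Cl
Reagents that add atoms: none
Why: The Grignard reagent adds to the aldehyde at −78 °C, alkoxide 10 takes over the neighbouring Boc group to give phenoxide 11, and on warming 11 expels tert-butyl carbonate to unveil methide 12, which the electron-rich vinyl ether traps in an inverse-electron-demand hetero-Diels–Alder reaction; the closest known reaction type is the Grignard-triggered o-quinone methide generation from o-Boc-oxybenzaldehydes with cycloaddition to chiral vinyl ethers. Ring C closes by intermolecular [4+2] cycloaddition of the heterodiene O5=C5–C6=chain C3 with the two vinyl carbons, so O5–chain C1 and chain C2–C3 form together after chain C3–C4 has been made by the Grignard addition. The acetal carbon C2 is set by the auxiliary: with the enol ether s-trans and the carbinol C–H in its plane, the phenyl group covers one face and the heterodiene adds to the other. The benzylic carbon C4 follows from it through the endo position of the alkoxy group on the E methide (pentyl anti to the carbonyl), which places pentyl and alkoxy cis and should give 4R. The step needs chemoselectivity (attack at the aldehyde and not at the carbonates or the C–Br bond, migration of the ortho carbonate only), which is secured by the low temperature, by the para carbonate having no neighbouring alkoxide, and by the excess of vinyl ether that intercepts the methide before it can dimerise. All stereoisomeric by-products are diastereomers of 13 and can be removed by chromatography before C2 is oxidised.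

Step 8
Reactants: 13 tert-butyl (2R,4R)-6-bromo-5-methoxy-4-pentyl-2-{[(1S,2R)-2-phenylcyclohexyl]oxy}chroman-7-yl carbonate
Product: 14 tert-butyl (4R)-6-bromo-2-hydroxy-5-methoxy-4-pentylchroman-7-yl carbonate (lactol, both anomers)
Conditions: CSA (cat.), THF–H2O (4:1), 40 °C
Reagents that add atoms: water, O
Why: acid-catalysed hydrolysis of the mixed aryl alkyl acetal, in which aryloxide is the good leaving group, should proceed under mild acid that leaves the aryl tert-butyl carbonate and the C4 centre alone, and it returns the auxiliary.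

Step 9
Reactants: 14 tert-butyl (4R)-6-bromo-2-hydroxy-5-methoxy-4-pentylchroman-7-yl carbonate
Product: 15 tert-butyl (R)-6-bromo-5-methoxy-2-oxo-4-pentylchroman-7-yl carbonate
Conditions: n-Pr4N[RuO4] (5 mol%), NMO, 4 Å MS, CH2Cl2, rt
Reagents that add atoms: none
Why: the Ley–Griffith oxidation converts lactols into lactones under neutral anhydrous conditions that spare the carbonate, the bromide and the benzylic stereocentre.

Step 10
Reactants: 15 tert-butyl (R)-6-bromo-5-methoxy-2-oxo-4-pentylchroman-7-yl carbonate
Product: 16 (R)-6-bromo-7-hydroxy-5-methoxy-4-pentylchroman-2-one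
Conditions: TFA, CH2Cl2, 0 °C
Reagents that add atoms: none
Why: acidolysis of the aryl tert-butyl carbonate (loss of isobutene and CO2) frees the 7-hydroxyl, and the lactone, the methyl ether and the bromide are stable to cold TFA.

Step 11
Reactants: 16 (R)-6-bromo-7-hydroxy-5-methoxy-4-pentylchroman-2-one; 17 tigloyl chloride ((E)-2-methylbut-2-enoyl chloride)
Product: 19 (R)-6-bromo-7-hydroxy-5-methoxy-8-[(E)-2-methylbut-2-enoyl]-4-pentylchroman-2-one, via aryl tiglate 18 (not isolated)
Conditions: 17 (1.5 equiv), AlCl3 (3 equiv), ClCH2CH2Cl, 0 → 40 °C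
Reagents that add atoms: none
Why: Friedel–Crafts acylation by way of O-acylation and Fries shift can only reach C8 of the chromanone (the later C4a), the single unsubstituted arene carbon, ortho to the phenol and para to the methoxy group, because bromine blocks the other ortho site.

Step 12
Reactants: 19 (R)-6-bromo-7-hydroxy-5-methoxy-8-[(E)-2-methylbut-2-enoyl]-4-pentylchroman-2-one
Product: 20 (4R,8S,9R)-6-bromo-5-methoxy-8,9-dimethyl-4-pentyl-3,4,8,9-tetrahydro-2H,10H-pyrano[2,3-f]chromene-2,10-dione
Conditions: quinidine (0.2 equiv), PhCl, 15 °C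
Reagents that add atoms: none
Why: in this cinchona-alkaloid-catalysed intramolecular oxa-Michael addition the quinidinium phenoxide ion pair should deliver the only free phenol oxygen (the other ortho oxygen is held in the lactone) to one face of the tigloyl β-carbon to set C8 (S), and kinetic protonation of the enol should give the cis C9 (R) centre, as in the closely related closure of 7-hydroxy-8-tigloylcoumarins.

Step 13
Reactants: 20 (4R,8S,9R)-6-bromo-5-methoxy-8,9-dimethyl-4-pentyl-3,4,8,9-tetrahydro-2H,10H-pyrano[2,3-f]chromene-2,10-dione; 21 tributyl(3-methylbut-2-enyl)stannane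
Product: 22 (4R,8S,9R)-5-methoxy-8,9-dimethyl-6-(3-methylbut-2-enyl)-4-pentyl-3,4,8,9-tetrahydro-2H,10H-pyrano[2,3-f]chromene-2,10-dione
Conditions: 21 (1.5 equiv), Pd(PPh3)4 (10 mol%), DMF, 90 °C
Reagents that add atoms: none
Why: in the Stille coupling zerovalent palladium inserts into the aryl bromide, the allyl group is transferred from tin and reductive elimination at the less substituted allyl terminus should give the linear prenyl arene under neutral conditions that do not epimerise the cis-chromanone or open the lactone.

Step 14
Reactants: 22 (4R,8S,9R)-5-methoxy-8,9-dimethyl-6-(3-methylbut-2-enyl)-4-pentyl-3,4,8,9-tetrahydro-2H,10H-pyrano[2,3-f]chromene-2,10-dione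
Product: 23 (3R)-3-[(2S,3R)-5-hydroxy-7-methoxy-2,3-dimethyl-8-(3-methylbut-2-enyl)-4-oxochroman-6-yl]octanoic acid (CNP0217102.1)
Conditions: LiOH·H2O (3 equiv), THF–H2O, 0 °C; then 0.5 M HCl to pH 3–4, 0 °C
Reagents that add atoms: lithium hydroxide, [Li+].[OH-]
Why: saponification of the aryl lactone by hydroxide is expected to be much faster than enolisation of the ketone, the phenoxide then formed is conjugated to the C4 carbonyl and so protects C3 from epimerisation and retro-Michael opening, and cold acidification should give the acid with the 5-hydroxyl hydrogen-bonded to the ketone, which disfavours relactonisation.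

**Compound list**

1 | 2,4,6-trihydroxybenzaldehyde | O=Cc1c(O)cc(O)cc1O | starting material
2 | 2-hydroxy-4,6-bis(methoxymethoxy)benzaldehyde | O=Cc1c(O)cc(OCOC)cc1OCOC | intermediate
3 | 3-bromo-2-hydroxy-4,6-bis(methoxymethoxy)benzaldehyde | O=Cc1c(O)c(Br)c(OCOC)cc1OCOC | intermediate
4 | 3-bromo-2-methoxy-4,6-bis(methoxymethoxy)benzaldehyde | COc1c(Br)c(OCOC)cc(OCOC)c1C=O | intermediate
5 | 3-bromo-4,6-dihydroxy-2-methoxybenzaldehyde | COc1c(Br)c(O)cc(O)c1C=O | intermediate
6 | 3-bromo-4,6-bis(tert-butoxycarbonyloxy)-2-methoxybenzaldehyde | COc1c(Br)c(OC(=O)OC(C)(C)C)cc(OC(=O)OC(C)(C)C)c1C=O | intermediate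
7 | (1S,2R)-trans-2-phenylcyclohexanol | O[C@H]1CCCC[C@@H]1c1ccccc1 | starting material
8 | (1S,2R)-trans-2-phenylcyclohexyl vinyl ether | C=CO[C@H]1CCCC[C@@H]1c1ccccc1 | intermediate
9 | pentylmagnesium bromide | CCCCC[Mg]Br | starting material
10 | bromomagnesium 1-[3-bromo-4,6-bis(tert-butoxycarbonyloxy)-2-methoxyphenyl]hexan-1-olate (formed in the flask, not isolated) | CCCCCC(O[Mg]Br)c1c(OC)c(Br)c(OC(=O)OC(C)(C)C)cc1OC(=O)OC(C)(C)C | intermediate
11 | bromomagnesium 4-bromo-5-(tert-butoxycarbonyloxy)-2-[1-(tert-butoxycarbonyloxy)hexyl]-3-methoxyphenolate (formed in the flask, not isolated) | CCCCCC(OC(=O)OC(C)(C)C)c1c(OC)c(Br)c(OC(=O)OC(C)(C)C)cc1O[Mg]Br | intermediate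
12 | (6E)-4-bromo-3-(tert-butoxycarbonyloxy)-6-hexylidene-5-methoxycyclohexa-2,4-dien-1-one, the o-quinone methide (formed in the flask, not isolated) | CCCCC/C=C1/C(=O)C=C(OC(=O)OC(C)(C)C)C(Br)=C1OC | intermediate
13 | tert-butyl (2R,4R)-6-bromo-5-methoxy-4-pentyl-2-{[(1S,2R)-2-phenylcyclohexyl]oxy}chroman-7-yl carbonate | CCCCC[C@@H]1C[C@H](O[C@H]2CCCC[C@@H]2c2ccccc2)Oc2cc(OC(=O)OC(C)(C)C)c(Br)c(OC)c12 | intermediate
14 | tert-butyl (4R)-6-bromo-2-hydroxy-5-methoxy-4-pentylchroman-7-yl carbonate (lactol, both anomers) | CCCCC[C@@H]1CC(O)Oc2cc(OC(=O)OC(C)(C)C)c(Br)c(OC)c12 | intermediate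
15 | tert-butyl (R)-6-bromo-5-methoxy-2-oxo-4-pentylchroman-7-yl carbonate | CCCCC[C@@H]1CC(=O)Oc2cc(OC(=O)OC(C)(C)C)c(Br)c(OC)c12 | intermediate
16 | (R)-6-bromo-7-hydroxy-5-methoxy-4-pentylchroman-2-one | CCCCC[C@@H]1CC(=O)Oc2cc(O)c(Br)c(OC)c12 | intermediate
17 | tigloyl chloride, (E)-2-methylbut-2-enoyl chloride | C/C=C(\C)C(Cl)=O | starting material
18 | (R)-6-bromo-5-methoxy-2-oxo-4-pentylchroman-7-yl (E)-2-methylbut-2-enoate (formed in the flask, not isolated) | CCCCC[C@@H]1CC(=O)Oc2cc(OC(=O)/C(C)=C/C)c(Br)c(OC)c12 | intermediate
19 | (R)-6-bromo-7-hydroxy-5-methoxy-8-[(E)-2-methylbut-2-enoyl]-4-pentylchroman-2-one | CCCCC[C@@H]1CC(=O)Oc2c(C(=O)/C(C)=C/C)c(O)c(Br)c(OC)c12 | intermediate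
20 | (4R,8S,9R)-6-bromo-5-methoxy-8,9-dimethyl-4-pentyl-3,4,8,9-tetrahydro-2H,10H-pyrano[2,3-f]chromene-2,10-dione | CCCCC[C@@H]1CC(=O)Oc2c3c(c(Br)c(OC)c12)O[C@@H](C)[C@@H](C)C3=O | intermediate
21 | tributyl(3-methylbut-2-enyl)stannane | CCCC[Sn](CCCC)(CCCC)CC=C(C)C | starting material
22 | (4R,8S,9R)-5-methoxy-8,9-dimethyl-6-(3-methylbut-2-enyl)-4-pentyl-3,4,8,9-tetrahydro-2H,10H-pyrano[2,3-f]chromene-2,10-dione | CCCCC[C@@H]1CC(=O)Oc2c3c(c(CC=C(C)C)c(OC)c12)O[C@@H](C)[C@@H](C)C3=O | intermediate
23 | (3R)-3-[(2S,3R)-5-hydroxy-7-methoxy-2,3-dimethyl-8-(3-methylbut-2-enyl)-4-oxochroman-6-yl]octanoic acid | CCCCC[C@H](CC(=O)O)c1c(O)c2c(c(CC=C(C)C)c1OC)O[C@@H](C)[C@@H](C)C2=O | target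

**Count and risks**

Total steps: 14. Longest linear sequence: 13 steps (steps 1–5 and 7–14, from 2,4,6-trihydroxybenzaldehyde); step 6 is a one-step side branch.

Step 7. The methoxy group flanking the methide carbon may erode the E preference of the methide, or the auxiliary may shield the enol ether less well than assumed. Either would lower the configurational purity at chain C3 once the acetal carbon is oxidised, and the methide may also dimerise before it is trapped. Fallback: setting out from 5, a Wittig olefination with ethyl (triphenylphosphoranylidene)acetate in N,N-diethylaniline at reflux would give ethyl (E)-3-(3-bromo-4,6-dihydroxy-2-methoxyphenyl)acrylate F1. In the same pot F1 should isomerise and lactonise to 6-bromo-7-hydroxy-5-methoxy-2H-chromen-2-one F2. Boc protection (Boc2O, DMAP) would give tert-butyl 6-bromo-5-methoxy-2-oxo-2H-chromen-7-yl carbonate F3. Copper-catalysed asymmetric conjugate addition of 9 to F3 (CuBr·SMe2, a ferrocenyl diphosphine of the Josiphos family with the enantiomer chosen for 4R, t-BuOMe, −75 °C) would then return to the route at 15.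

Step 12. Ion pairing between the alkaloid and the bromine-flanked phenoxide may give too little facial control, and the pseudoenantiomeric alkaloid is often the less selective one; slow epimerisation at C9 would also erode the cis relationship. Fallback: setting out from 19, closure with an achiral amine (Et3N, CH2Cl2, 0 °C) under kinetic control would give the cis pair, 20 together with (4R,8R,9S)-6-bromo-5-methoxy-8,9-dimethyl-4-pentyl-3,4,8,9-tetrahydro-2H,10H-pyrano[2,3-f]chromene-2,10-dione F4. Because the benzylic centre is already fixed, the two are diastereomers and would be separated by preparative HPLC. F4 can be returned to the mixture by base-mediated ring opening and reclosure (retro-oxa-Michael/oxa-Michael), so the sequence comes back to the route at 20.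

Step 13. The allyl group may be transferred through its tertiary terminus to give the reverse-prenyl isomer; oxidative addition into the doubly ortho-oxygenated C–Br bond may also be slow enough for protodebromination or thermal epimerisation of the cis-chromanone to compete. Fallback: setting out from 20, Stille coupling with allyltributylstannane (Pd(PPh3)4, DMF, 80 °C), which has no regiochemical ambiguity, would give (4R,8S,9R)-6-allyl-5-methoxy-8,9-dimethyl-4-pentyl-3,4,8,9-tetrahydro-2H,10H-pyrano[2,3-f]chromene-2,10-dione F5. Olefin cross-metathesis of F5 with 2-methyl-2-butene (second-generation Grubbs catalyst, CH2Cl2, 40 °C) would then return to the route at 22.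

**Further compounds**

F1 | step 7 | ethyl (E)-3-(3-bromo-4,6-dihydroxy-2-methoxyphenyl)acrylate | CCOC(=O)/C=C/c1c(O)cc(O)c(Br)c1OC
F2 | step 7 | 6-bromo-7-hydroxy-5-methoxy-2H-chromen-2-one | O=c1ccc2c(OC)c(Br)c(O)cc2o1
F3 | step 7 | tert-butyl 6-bromo-5-methoxy-2-oxo-2H-chromen-7-yl carbonate | CC(C)(C)OC(=O)Oc1cc2oc(=O)ccc2c(OC)c1Br
F4 | step 12 | (4R,8R,9S)-6-bromo-5-methoxy-8,9-dimethyl-4-pentyl-3,4,8,9-tetrahydro-2H,10H-pyrano[2,3-f]chromene-2,10-dione | CCCCC[C@@H]1CC(=O)Oc2c3c(c(Br)c(OC)c12)O[C@H](C)[C@H](C)C3=O
F5 | step 13 | (4R,8S,9R)-6-allyl-5-methoxy-8,9-dimethyl-4-pentyl-3,4,8,9-tetrahydro-2H,10H-pyrano[2,3-f]chromene-2,10-dione | CCCCC[C@@H]1CC(=O)Oc2c3c(c(CC=C)c(OC)c12)O[C@@H](C)[C@@H](C)C3=O
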